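# Synthesis plan for 1,5-dibromo-3-(2,4-dibromophenoxy)-2-methoxybenzene (5)

## The problem

1. Compound 5 is two benzene rings joined only through one oxygen. Ring A is numbered from the methoxy carbon (C1 OMe, C2 Br, C4 Br, C6 O-aryl). Ring B is numbered from the ether carbon (C1' O, C2' Br, C4' Br). There is no ring fusion, no chain and no stereogenic element.
2. The one strategic bond is O1'–C6. It must be made in the presence of four aryl C–Br bonds, each a coupling site for copper or palladium. Neither ring carries an acceptor group that would allow SNAr.
3. The second task is positional certainty. Six substituents must sit at defined places, and the isomeric brominated diphenyl ethers from loose halogenation are very hard to separate.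
4. In ring A both bromines are ortho and para to the oxygen at C1 and meta to the oxygen at C6. Only the C1 oxygen can therefore have acted as the directing group.
5. The feature that opens the problem is that rings A and B carry the same pattern: oxygen at position 1, bromine at positions 2 and 4. The ether bond runs from O1' of ring B to C6 of ring A, the only unsubstituted ortho or para carbon of that ring. Compound 5 is thus the methyl ether of the O1'–C6 dehydrodimer 4 of a single monomer, 2,4-dibromophenol 1.
6. O1' and C6 are both nucleophilic sites of 1. Their union needs the removal of two electrons and two protons, which is an oxidative coupling of like polarity.
7. The C–Br bonds are sensitive to light, reducing metals, organometallic reagents and low-valent transition metals. The 2-(2-bromophenoxy)phenol motif of 4 can close to a brominated dibenzo-p-dioxin under heat, strong base, copper or UV light.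
8. No stereocentre has to be controlled. The only sp3 ring carbon of the route, C6 of dienone 3, is transient.

## Retrosynthesis

**Cut 1, the O–CH3 bond at C1 of 5, giving phenol 4.**
- This bond is cut first because an anisole ring cannot be oxidised to a phenoxyl radical. Cutting the diaryl ether of 5 directly would leave ring A without the function that activates C6.
- Phenol 4 is simpler by only one carbon. The gain is functional: the free hydroxyl at C1 reveals ring A as a phenol of the same kind as ring B.
- Phenol 4 has a single hydroxyl, so the forward reaction has no selectivity problem.
- The forward reaction must alkylate an acidic phenol flanked on both sides, at room temperature and in the dark, so that the phenolate does not displace the bromide at C2'.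

**Cut 2, the O1'–C6 bond of 4, through dienone 3 to two radicals 2, that is to two molecules of 1.**
- The neighbouring cut, O1'–C1' on the other side of the ether oxygen, gives two different brominated halves, each needing its own synthesis. It also requires an aryl electrophile in a molecule full of C–Br bonds.
- The homolytic O1'–C6 cut gives two identical halves.
- The simplification is large. A C12 tetrabromide with six placed substituents falls to one commercial C6 monomer that already holds both oxygens and all four bromines in their final positions.
- The forward reaction must achieve one-electron oxidation of 1 to 2 and pairing of the oxygen of one radical with C6 of the other rather than C6 with C6. It must also allow tautomerisation of 3 to 4 and stop at the dimer.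

**No further cut.** Monomer 1 is an article of commerce. The C–Br bonds are deliberately left uncut, so that no bromine is placed on the diaryl ether itself.

## Roads not taken

**Alternative 1:** the most obvious plan. The ether is cut into two different, fully brominated halves that are joined as nucleophile and electrophile.
- Ullmann, Chan–Lam and Buchwald–Hartwig couplings are compromised by the four competing C–Br bonds, and SNAr lacks an activating group.
- The forward key step would therefore be the metal-free O-arylation of 3,5-dibromo-2-methoxyphenol A1 by bis(2,4-dibromophenyl)iodonium tetrafluoroborate A2.
- The bond formation itself is sound, but the run-up is long. Both bromines of A1 are meta to its hydroxyl, so A1 cannot come from bromination of a phenol. Its hydroxyl must be brought in indirectly after the bromines.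
- A2 must be built from 2,4-dibromo-1-iodobenzene A3 and returns one of its two aryl groups as A3.
- Two separate building-block syntheses converge on one bond, and the identity of the two rings goes unused. The chosen plan needs two steps from one monomer.

**Alternative 2:** all four C–Br bonds are cut. The forward key step is exhaustive bromination of 2-phenoxyphenol A4 to 4.
- The route is equally short, and the first three brominations follow the directing groups as far as 2,4-dibromo-6-(4-bromophenoxy)phenol A5.
- The fourth bromine must enter C2' of a ring already deactivated by its para bromine. The oxygen lone pair of that ring is also shared with an electron-poor dibromophenol ring.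
- Competing events are ipso attack at C4 of the phenol ring, giving a bromodienone, and attack at the remaining positions of ring A.
- Under- and over-bromination give congeners that differ by one bromine, the separation known to be worst in this class.
- In the chosen plan every bromine is fixed in the monomer. By-products differ from 4 in size or in the number of hydroxyl groups.
- Alternative 2 also buys the ether bond instead of making it.

**Alternative 3:** the same O1'–C6 cut, with polarity reversal at C6 by a carbene.
- Nitration and reduction of 1 would give 2-amino-4,6-dibromophenol A6. Diazotisation would give the ortho-quinone diazide 2,4-dibromo-6-diazocyclohexa-2,4-dien-1-one A7.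
- The forward key step is a rhodium(II)-catalysed O–H insertion of the derived carbenoid into 1. This would pass through the same dienone 3 to 4.
- The plan is regiospecific and free of over-oxidation. It spends three extra steps placing a nitrogen at C6 only to expel it, and it handles an energetic diazo compound.
- It must also suppress Wolff ring contraction, the characteristic reaction of ortho-quinone diazides.
- The chosen plan activates the C6–H bond directly.

Key step: step 1

Assumption: 5 has no stereocentre and no hindered axis and is achiral, so the demand for a single enantiomer is met by any sample. Horseradish peroxidase is taken as a commercial catalyst.

## Steps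

Step 1
Reactants: 1 2,4-dibromophenol (two molecules)
Product: 4 2,4-dibromo-6-(2,4-dibromophenoxy)phenol, via 2,4-dibromophenoxyl radical 2 (not isolated), via aryloxy-dienone tautomer 3 (not isolated)
Conditions: horseradish peroxidase (cat.), 30% aq. H2O2 (0.25 equiv, syringe pump), phosphate buffer pH 6.5 / toluene (1:1, gentle stirring, two layers kept), 20 °C, dark; unreacted 1 recovered and recycled
Reagents that add atoms: none
Why: Biomimetic dehydrodimerisation (phenol oxidative coupling): the peroxidase takes one electron and one proton from each of two molecules of 1 per molecule of H2O2 and releases the free radical 2 into the aqueous layer. Radical 2 carries its spin on O1, C2, C4 and C6; pairing of O1' of one radical with C6 of a second gives dienone 3, the only O–C adduct with a hydrogen at the new sp3 carbon, which can therefore tautomerise irreversibly to phenol 4, whereas adducts at the bromine-bearing C2 and C4 cannot enolise and are expected largely to revert by homolysis, as quinol ethers do. The closest known reaction type is the peroxidase-, laccase- or manganese(IV) oxide-mediated dimerisation of 2,4-dihalophenols, which is known to form this 2-aryloxyphenol connectivity, together with the anodic and thallium(III) C–O couplings of ortho-brominated phenols used for isodityrosine-type ethers. No ring is closed and no lasting stereocentre is made: C6 of 3 forms as a racemate and is flattened on tautomerisation. The first selectivity, O–C6 against C6–C6' pairing, rests on the higher spin density at oxygen than at an ortho carbon, on the two degenerate O–C6 combinations per encounter and on kinetic control at 20 °C, and the bis-phenol from C–C pairing is more polar and should be removable by chromatography. The second selectivity, dimer against further oxidation, is the weak point because 4 is at least as oxidisable as 1; it is addressed by the toluene layer, which feeds 1 into the water and withdraws the far more lipophilic 4 from the phase in which radicals are made, and by supplying only half of the oxidant needed for full conversion. The four C–Br bonds are inert to the ferryl haem, and this peroxidase does not oxidise bromide at this pH, so bromine cannot be scrambled.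

Step 2
Reactants: 4 2,4-dibromo-6-(2,4-dibromophenoxy)phenol
Product: 5 1,5-dibromo-3-(2,4-dibromophenoxy)-2-methoxybenzene
Conditions: MeI (1.5 equiv), K2CO3 (2 equiv), acetone, 20 °C, dark
Reagents that add atoms: iodomethane, CI
Why: Williamson ether synthesis: the phenol, acidified by two bromines and the aryloxy group, should be fully deprotonated by carbonate, and iodomethane is small enough to reach an oxygen flanked at both ortho positions. Room temperature and exclusion of light keep the phenolate from displacing the C2' bromide and keep the C–Br bonds intact.

## Compound list

1 | 2,4-dibromophenol | Oc1ccc(Br)cc1Br | starting material
2 | 2,4-dibromophenoxyl radical (not isolated) | [O]c1ccc(Br)cc1Br | intermediate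
3 | 2,4-dibromo-6-(2,4-dibromophenoxy)cyclohexa-2,4-dien-1-one (racemic at C6, not isolated) | O=C1C(Br)=CC(Br)=CC1Oc1ccc(Br)cc1Br | intermediate
4 | 2,4-dibromo-6-(2,4-dibromophenoxy)phenol | Oc1c(Br)cc(Br)cc1Oc1ccc(Br)cc1Br | intermediate
5 | 1,5-dibromo-3-(2,4-dibromophenoxy)-2-methoxybenzene | COc1c(Br)cc(Br)cc1Oc1ccc(Br)cc1Br | target

## Step count and least certain steps

Total step count: 2. Longest linear sequence: 2 steps. The route has only two steps, so both are assessed.

**Step 1 (key step).** Three processes threaten it.
- The product phenol can be oxidised further. Its radical has no free ortho or para carbon and can only add through oxygen to C6 of a monomer radical, which grows the chain. In water it can also lose the para bromide on the way to a quinone. This is the main risk, because radical exchange between phenols is fast and the aryloxy group makes the product slightly easier to oxidise than the monomer.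
- The two free ortho carbons can pair (C–C coupling) in place of O–C pairing.
- Pairing at the bromine-bearing carbons may be followed by bromide loss instead of reversion, and oligomer deposits may slowly inactivate the enzyme.

*Fallback, setting out from 1 and returning at 5.* Monomer 1 is kept as the source of both rings, and the radical pairing is replaced by a polar, metal-free O-arylation.
- Iodination of 1 at C6, its only free activated position (NIS, cat. TsOH, MeCN), would give 2,4-dibromo-6-iodophenol F1.
- Methylation (MeI, K2CO3, acetone) would give 1,5-dibromo-3-iodo-2-methoxybenzene F2.
- Oxidation with mCPBA and TsOH, then capture by 1,3,5-trimethoxybenzene, would give (3,5-dibromo-2-methoxyphenyl)(2,4,6-trimethoxyphenyl)iodonium tosylate F3.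
- A second portion of 1 with K2CO3 in MeCN at about 50 °C should then undergo ligand coupling at iodine(III). The electron-rich trimethoxyphenyl group stays on iodine, and the ortho-substituted dibromoanisyl group passes to the phenolate oxygen, giving 5 directly.
- The sequence has four steps, touches no C–Br bond and also bypasses step 2.

**Step 2.** Alkylation may be slow at an oxygen flanked on both sides. If the mixture is then heated or exposed to light, the phenolate may displace the C2' bromide intramolecularly and close a dioxin ring. This is a loss of material and a safety concern.

*Fallback, setting out from 4 and returning at 5.* This is a Mitsunobu etherification with methanol (PPh3, DIAD, THF, 0 to 20 °C). The alcohol is activated as a methoxyphosphonium ion and the acidic phenol serves as the pronucleophile. No inorganic base or heating is used. This fallback makes no new compound (F0).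

## Further compounds

F1 | step 1 | 2,4-dibromo-6-iodophenol | Oc1c(Br)cc(Br)cc1I
F2 | step 1 | 1,5-dibromo-3-iodo-2-methoxybenzene | COc1c(Br)cc(Br)cc1I
F3 | step 1 | (3,5-dibromo-2-methoxyphenyl)(2,4,6-trimethoxyphenyl)iodonium tosylate | COc1cc(OC)c([I+]c2cc(Br)cc(Br)c2OC)c(OC)c1.Cc1ccc(cc1)S(=O)(=O)[O-]
F0 | step 2 | none | none
A1 | alternative 1 | 3,5-dibromo-2-methoxyphenol | COc1c(O)cc(Br)cc1Br
A2 | alternative 1 | bis(2,4-dibromophenyl)iodonium tetrafluoroborate | Brc1ccc([I+]c2ccc(Br)cc2Br)c(Br)c1.F[B-](F)(F)F
A3 | alternative 1 | 2,4-dibromo-1-iodobenzene | Brc1ccc(I)c(Br)c1
A4 | alternative 2 | 2-phenoxyphenol | Oc1ccccc1Oc1ccccc1
A5 | alternative 2 | 2,4-dibromo-6-(4-bromophenoxy)phenol | Oc1c(Br)cc(Br)cc1Oc1ccc(Br)cc1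
A6 | alternative 3 | 2-amino-4,6-dibromophenol | Nc1cc(Br)cc(Br)c1O
A7 | alternative 3 | 2,4-dibromo-6-diazocyclohexa-2,4-dien-1-one | O=C1C(Br)=CC(Br)=CC1=[N+]=[N-]
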